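If E vanishes within hours while Q stands still, hold E at a small steady level, the quasi-steady state, and reckon with what the limiting reagent leaves in Q.

| flask | L | J | X | remark | time |
|---|---|---|---|---|---|
| dusk | 0.12 M | 0.048 M | 0.10 mM | run made earlier |  |
| autumn | 0.12 M | 0.19 M | 0.10 mM | run made earlier |  |
| noon | 0.18 M | 0.096 M | 0.10 mM | run made earlier |  |
| flask | 0.12 M | 0.0960 M | 0.10 mM |  | 12 h |

| run | time / h | E / % | Q / % |
|---|---|---|---|
| dusk | 1.00 | 8 | 8 |
| dusk | 3.00 | 1 | 14 |
| dusk | 6.00 | 3 | 15 |
| dusk | 8.00 | 0 | 14 |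
| dusk | 12.0 | 0 | 14 |
| autumn | 2.50 | 1 | 34 |
| autumn | 5.00 | 1 | 35 |
| autumn | 8.00 | 3 | 34 |
| autumn | 10.0 | 1 | 37 |
| autumn | 12.0 | 0 | 37 |
| noon | 1.00 | 6 | 13 |
| noon | 3.00 | 3 | 20 |
| noon | 6.00 | 0 | 18 |
| noon | 8.00 | 0 | 22 |
| noon | 12.0 | 0 | 18 |

(each reading ± 1.5 percentage points)

- amounts and yields of E count G too
- given per volume of solution although it is solid: G
- on the list of suspects stand: L + J <-> Q; 2 X <-> Z; G <-> E; L + J <-> E; E -> D; E + X <-> Q + X

- ratio of E to Q at 2.0 min
- ratio of E to Q at 12 h
- which of E and Q there is more of at 12 h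

Climb the ladder of time scales from the fastest rung. In the first hour, the dusk run reads E 8 % beside Q 8 % at 1.00 h, so Q forms early; reckon it as born beside E, not out of E. Within a few hours, that run reads E 1 % at 3.00 h, close to the scatter of 1.5 percentage points, so stop counting E as a store. On the slowest rung Q stays flat, so average its plateau and divide by the charge of the limiting reagent, both as concentrations.

| Run | Limiting reagent | Q share |
|---|---|---|
| dusk | J | 0.356 |
| autumn | L | 0.354 |
| noon | J | 0.366 |

Take the mean, 0.359, as the Q share, plateau Q per limiting reagent charged, and send the remainder through E to D.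

Now reckon this flask. J is the limiting reagent, 0.0960 M against 0.12 M of L, so expect Q at 12 h to be 28.7 % of the L charged. Back on the first rung, the share is a late, net figure, and the first readings come later than 2.0 min, so take its remainder over the share, 1.79, as E over Q at 2.0 min only roughly: it leaves out any E that goes back to L and J before the plateau, and such E puts the early ratio higher. The runs read E 0 %, 0 % and 0 % at 12.0 h, so expect Q to lead at 12 h, with a ratio too small to reckon from such readings.

The forecast, holding that “E is therefore the fast kinetic product”, gives 30 at 2.0 min, 0.03 at 12 h, and Q in the lead.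

The flask gives 2.44 at 2.0 min and 0.00429 at 12 h, with 0.127 % of E and 29.6 % of Q.

    L + J ⇌ Q (K = 3100 M⁻¹, k = 3.30 M⁻¹ h⁻¹)
    2 X ⇌ Z (K = 23000 M⁻¹, k = 2900 M⁻¹ h⁻¹)
    G ⇌ E, rate k3*(cs3 - [E]) while solid is left; crystals form when [E] > cs3 (solubility = 0.0660 M, k = 9.00 h⁻¹)
    L + J ⇌ E (K = 9.50 M⁻¹, k = 8.50 M⁻¹ h⁻¹)
    E → D (k = 1.90 h⁻¹)
    E + X ⇌ Q + X, rate k6*[X]*[E] forward; the back reaction follows from the equilibrium constant (k = 950 M⁻¹ h⁻¹)

Compare two of the ways out of E: it goes on to D with 1.9 h⁻¹ and back to L and J with 0.895 h⁻¹, a faster step, so of the 2.58 parts entering E for each part entering Q, 1.75 go on, a Q share of 0.363. Apply the share read from the runs to a neighbour flask charged with 0.024 M of J: it gives 7.18 % of the L charged, and that flask holds 7.55 % of Q.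

The data are calculated on assumed constants, noise included.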